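Retrosynthesis: the C16=C17 alkene, the two acetates and the C6 hydroxyl are adjusted last. The cuts then follow in this order: C13–C16 (ring D); C9–C11 together with C8–C14 (ring C); C8=C9 and the C20–O–C7 ester bond (δ-lactone); finally C10–C9, C5–C6 and C10–C20 on a ring A made from benzoic acid.
Enabling feature: C8 is the α-carbon of a β-keto δ-lactone (C7 lactone carbonyl, C15 ketone), and the lactone ring C7–O–C20–C10–C9–C8 is spiro-joined to ring A at C10. With a C8=C9 double bond this ring is a doubly activated dienophile. The equatorial oxygen on C1, gauche to C9 across C1–C10, can hold the C11–C14 diene through silicon.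
Forward order of rings: ring A (Birch), temporary oxasilinane C19–O–Si–C6 (radical), δ-lactone (Knoevenagel), ring C plus temporary oxasilinane C1–O–Si–C11 (Diels–Alder), ring D (allylsilane on oxocarbenium).
Stereochemistry: C4 comes from a catalyst-controlled desymmetrising conjugate reduction. C5, C10 and C1 are relayed from C4 by the substrate. C9 and C8 come from the tether and suprafacial addition in the key step. C13 comes from the only possible bridging mode.
Key step: step 25

Numbering: ent-kaurane numbers of the target are used throughout. Ring A is C1–C5 and C10; C18 (CH3) and C19 (CH2O) sit on C4, C6 on C5, C9 and C20 on C10. Ring C is C8, C9, C11–C14. Ring D is C8, C14, C13, C16, C15, with C17 on C16. The "top face" of ring A carries C19, C6, C20 and O-1; C18, H-5, C9 and H-1 are on the bottom face.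
Assumption: the sense of induction of the chiral copper hydride on dienone 6 cannot be predicted with certainty. The ligand antipode that gives (R)-8 is to be used.

Step 1
Reactants: 1 benzoic acid
Product: 3 1-methylcyclohexa-2,5-diene-1-carboxylic acid, via dilithium dienediolate 2 (not isolated)
Conditions: Li, NH3(l)/THF, −78 °C; then MeI, −78 °C → rt; aq HCl
Reagents that add atoms: iodomethane, CI
Why: Birch reductive alkylation: dissolving-metal reduction of the benzoate stops at the cross-conjugated dienediolate 2, which MeI alkylates at the ipso carbon, so the future C4 becomes quaternary (C18 methyl, C19 carboxyl) but is still prochiral.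

Step 2
Reactants: 3 1-methylcyclohexa-2,5-diene-1-carboxylic acid
Product: 4 (1-methylcyclohexa-2,5-dien-1-yl)methanol
Conditions: LiAlH4, Et2O, 0 °C → rt
Reagents that add atoms: none
Why: Hydride reduction of a carboxylic acid with LiAlH4; the unconjugated diene is inert and no stereocentre is involved.

Step 3
Reactants: 4 (1-methylcyclohexa-2,5-dien-1-yl)methanol
Product: 5 tert-butyldimethyl[(1-methylcyclohexa-2,5-dien-1-yl)methoxy]silane
Conditions: TBSCl, imidazole, CH2Cl2, rt
Reagents that add atoms: tert-butyldimethylsilyl chloride, CC(C)(C)[Si](C)(C)Cl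
Why: Standard silyl ether formation that masks the neopentyl C19 hydroxyl for the oxidation, iodination and carbonylation steps.

Step 4
Reactants: 5 TBS ether of the dienylmethanol
Product: 6 4-{[(tert-butyldimethylsilyl)oxy]methyl}-4-methylcyclohexa-2,5-dien-1-one
Conditions: Rh2(cap)4 (1 mol %), t-BuOOH (70% aq), K2CO3, CH2Cl2, rt
Reagents that add atoms: tert-butyl hydroperoxide, CC(C)(C)OO
Why: Dirhodium-catalysed allylic C–H oxidation with t-BuOOH attacks the only doubly allylic methylene, and since the quaternary carbon blocks aromatisation the cross-conjugated dienone is the expected product.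

Step 5
Reactants: 6 prochiral dienone
Product: 8 (R)-4-{[(tert-butyldimethylsilyl)oxy]methyl}-4-methylcyclohex-2-en-1-one, via silyl dienol ether 7 (not isolated)
Conditions: Cu(OAc)2·H2O (5 mol %), DTBM-SEGPHOS (5.5 mol %, antipode chosen for the R configuration at C4), (EtO)2MeSiH (1.1 equiv), toluene, −20 °C; then 1 M HCl, THF, 0 °C
Reagents that add atoms: none
Why: Catalytic enantioselective conjugate hydrosilylation (chiral copper hydride) used as a desymmetrisation: the ligand pocket distinguishes the two enantiotopic enone arms by the CH3/CH2OTBS difference at C4 and so fixes C4 as R, while the first reduction parks the product as silyl dienol ether 7, which is no longer an acceptor and is hydrolysed only in the work-up.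

Step 6
Reactants: 8 (R)-enone
Product: 9 (R)-4-{[(tert-butyldimethylsilyl)oxy]methyl}-2-iodo-4-methylcyclohex-2-en-1-one
Conditions: I2, pyridine/CH2Cl2, 0 °C → rt
Reagents that add atoms: iodine, II
Why: Amine-mediated α-iodination of an enone (conjugate addition of pyridine, iodination of the enolate, elimination) functionalises only the α-carbon C10 and leaves C4 untouched.

Step 7
Reactants: 9 (R)-2-iodoenone
Product: 10 methyl (R)-3-{[(tert-butyldimethylsilyl)oxy]methyl}-3-methyl-6-oxocyclohex-1-ene-1-carboxylate
Conditions: PdCl2(PPh3)2 (5 mol %), CO (1 atm), MeOH, Et3N, DMF, 50 °C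
Reagents that add atoms: carbon monoxide, [C-]#[O+]; methanol, CO
Why: Palladium-catalysed alkoxycarbonylation of an alkenyl iodide (oxidative addition, CO insertion, methanolysis) brings in C20 as the ester that will activate C5 toward the radical and make C10 nucleophilic afterwards.

Step 8
Reactants: 10 TBS-protected 2-carbomethoxy enone
Product: 11 methyl (R)-3-(hydroxymethyl)-3-methyl-6-oxocyclohex-1-ene-1-carboxylate
Conditions: HF·pyridine, THF, 0 °C → rt
Reagents that add atoms: none
Why: Acidic fluoride desilylation removes the TBS group without exposing the strongly electrophilic alkylidene β-keto ester to basic fluoride or alkoxide.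

Step 9
Reactants: 11 hydroxymethyl enone ester; 12 (bromomethyl)chlorodimethylsilane
Product: 13 methyl (R)-3-({[(bromomethyl)dimethylsilyl]oxy}methyl)-3-methyl-6-oxocyclohex-1-ene-1-carboxylate
Conditions: imidazole, CH2Cl2, 0 °C
Reagents that add atoms: none
Why: Simple O-silylation with a chlorosilane places the C6 carbon on the C19 oxygen; the labile ether is carried on after filtration only.

Step 10
Reactants: 13 bromomethylsilyl ether
Product: 14 cis-fused oxasilinane β-keto ester (ring A: C1 ketone and C10 CO2Me; ring C19–O–SiMe2–C6 on the top face; C10 epimers/enol)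
Conditions: Bu3SnH (slow addition), AIBN, benzene (0.01 M), reflux
Reagents that add atoms: none
Why: Silicon-tethered radical cyclisation (Nishiyama–Stork type): the nucleophilic α-silyl radical adds 6-exo to the electron-poor β-carbon C5, and because the O–Si–C tether starts at C19 the new C5–C6 bond can only form on the face cis to C19, which fixes C5 relative to C4.

Step 11
Reactants: 14 oxasilinane β-keto ester
Product: 15 β-keto ester with free C19 CH2OH and C6 CH2SiMe2Ph (both on the top face; C10 epimers/enol)
Conditions: PhLi (3 equiv), THF, −78 → 0 °C; aq NH4Cl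
Reagents that add atoms: phenyllithium, [Li]c1ccccc1
Why: Ring opening of a cyclic alkoxysilane by an organolithium: the first equivalent of PhLi converts the β-keto ester into its unreactive lithium enolate and the next attacks silicon and expels the C19 alkoxide, which turns the labile Si–O ring (it would otherwise shuttle to the cis C20 hydroxyl once that is set free) into a robust SiMe2Ph mask of the C6 hydroxyl.

Step 12
Reactants: 15 C19 alcohol
Product: 16 C19 benzyl ether of 15
Conditions: BnOC(=NH)CCl3, TfOH (cat.), CH2Cl2/cyclohexane, 0 °C → rt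
Reagents that add atoms: benzyl 2,2,2-trichloroacetimidate, N=C(OCc1ccccc1)C(Cl)(Cl)Cl
Why: Acid-catalysed benzylation with the trichloroacetimidate works on hindered alcohols and avoids base, which would C-alkylate the β-keto ester or drive O-19 onto the C20 ester.

Step 13
Reactants: 16 benzyl-protected β-keto ester
Product: 17 C10-quaternary keto ester (C9 CH2OH on the bottom face trans to C6; C20 CO2Me on the top face)
Conditions: aq HCHO (37%), KHCO3, THF, 0 °C → rt
Reagents that add atoms: formaldehyde, C=O
Why: Aldol-type C-hydroxymethylation of a β-keto ester with formaldehyde under mild base: the top face of the enolate is covered by the C5 CH2SiMe2Ph arm and the C19 CH2OBn group, so C9 should enter from the bottom face, trans to C6, which sets the C10 quaternary centre.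

Step 14
Reactants: 17 β-hydroxymethyl keto ester
Product: 18 1,9-diol ester (equatorial C1 hydroxyl on the top face cis to C20)
Conditions: Me4NBH(OAc)3, MeCN/AcOH, −30 °C
Reagents that add atoms: none
Why: Hydroxyl-directed triacetoxyborohydride reduction (Evans–Saksena type): boron bound to O-9 delivers hydride to the bottom face of C1, which is also the axial trajectory, so the new hydroxyl is equatorial and cis to C20, and the acidic medium suppresses retro-aldol loss of formaldehyde.

Step 15
Reactants: 18 1,9-diol ester
Product: 19 1,9-O-isopropylidene acetal (trans-fused 1,3-dioxane) of the methyl ester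
Conditions: Me2C(OMe)2, PPTS (cat.), CH2Cl2, rt
Reagents that add atoms: 2,2-dimethoxypropane, COC(C)(C)OC
Why: Acid-catalysed transketalisation ties the only two hydroxyls (equatorial O-1 and equatorial C9–O) into a trans-fused 1,3-dioxane, so that the alcohol released next is unique.

Step 16
Reactants: 19 acetonide ester
Product: 20 C20 primary alcohol (1,9-acetonide; 19-OBn; 6-SiMe2Ph)
Conditions: LiAlH4, THF, 0 °C → rt
Reagents that add atoms: none
Why: LiAlH4 reduction of the hindered ester gives the C20 carbinol as the only free hydroxyl; acetonide, benzyl ether and arylsilane are inert to hydride.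

Step 17
Reactants: 21 methyl acetate; 22 methyl 2,2-dimethoxypropanoate
Product: 24 methyl 4,4-dimethoxy-3-oxopentanoate, via lithium enolate 23 (not isolated)
Conditions: LDA (2.2 equiv), 21 (2.2 equiv), THF, −78 °C; then 22, −78 → 0 °C; aq NH4Cl
Reagents that add atoms: none
Why: Crossed Claisen condensation: 22 has no α-hydrogen and can only be the acceptor, and the extra enolate deprotonates the β-keto ester formed and so drives the reaction.

Step 18
Reactants: 20 C20 alcohol; 24 methyl 4,4-dimethoxy-3-oxopentanoate
Product: 25 C20 4,4-dimethoxy-3-oxopentanoate of 20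
Conditions: DMAP (0.3 equiv), toluene, reflux, 4 Å MS
Reagents that add atoms: none
Why: DMAP-catalysed transesterification of an enolisable β-keto ester (acylketene-type pathway) acylates even neopentyl alcohols, and removal of methanol by the sieves pulls the equilibrium.

Step 19
Reactants: 25 acetonide β-keto ester
Product: 26 1,9-diol carrying the C20 β-keto ester
Conditions: PPTS, MeOH, 40 °C
Reagents that add atoms: none
Why: Mild acid-catalysed methanolysis cleaves the acetonide, whereas the C16 dimethyl ketal is deactivated by the adjacent ketone and in methanol can only exchange with the solvent.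

Step 20
Reactants: 26 1,9-diol β-keto ester
Product: 28 ring-A-spiro 3-acyl-5,6-dihydropyran-2-one (C8=C9; C15 ketone; C16 dimethyl ketal; free equatorial C1 hydroxyl; 19-OBn; 6-SiMe2Ph), via C9 aldehyde 27 (not isolated)
Conditions: TEMPO (0.2 equiv), PhI(OAc)2 (1.1 equiv), CH2Cl2, rt; then piperidine (0.3 equiv), 4 Å MS, rt
Reagents that add atoms: none
Why: Oxoammonium (TEMPO) oxidation is far faster for the primary C9 carbinol than for the hindered secondary C1 carbinol, and the piperidinium acetate formed from the added piperidine and the liberated acetic acid then closes the six-membered lactone ring by intramolecular Knoevenagel condensation (C8=C9), the weakly acidic buffer keeping the β-hydroxy aldehyde from retro-aldol cleavage of C1–C10.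

Step 21
Reactants: 29 but-1-en-3-yne
Product: 31 (but-3-en-1-yn-1-yl)dimethylsilane, via lithium acetylide 30 (not isolated)
Conditions: n-BuLi, THF, −78 °C; then Me2SiHCl, −78 °C → rt
Reagents that add atoms: chlorodimethylsilane, C[SiH](C)Cl
Why: Deprotonation of the terminal alkyne and C-silylation of the acetylide with a chlorosilane; the Si–H bond survives and is the later handle for Si–Cl.

Step 22
Reactants: 31 enynylsilane
Product: 33 [(Z)-buta-1,3-dien-1-yl]dimethylsilane, via vinylalane 32 (not isolated)
Conditions: i-Bu2AlH, Et2O/hexane, 0 °C → rt; then H2O, 0 °C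
Reagents that add atoms: none
Why: Hydroalumination of a 1-silylalkyne in a donor solvent is a cis addition with aluminium on the silicon-bearing carbon, and protonolysis with retention gives the (Z)-alkenylsilane while the vinyl group and Si–H are untouched.

Step 23
Reactants: 33 (Z)-dienylhydrosilane
Product: 34 chloro(dimethyl)[(Z)-buta-1,3-dien-1-yl]silane
Conditions: trichloroisocyanuric acid (0.35 equiv), CH2Cl2, −20 → 0 °C; filtration
Reagents that add atoms: trichloroisocyanuric acid, O=C1N(Cl)C(=O)N(Cl)C(=O)N1Cl
Why: Chlorination of a hydrosilane with trichloroisocyanuric acid is fast at low temperature, forms no HCl and gives only insoluble cyanuric acid, so the filtered solution of the dienylchlorosilane can be used directly.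

Step 24
Reactants: 28 spiro acyl-dihydropyranone; 34 (Z)-dienylchlorosilane
Product: 35 C1 O-[(Z)-buta-1,3-dienyl]dimethylsilyl ether of 28
Conditions: imidazole, CH2Cl2, 0 °C
Reagents that add atoms: none
Why: O-silylation of the C1 hydroxyl with a small dialkyl(alkenyl)chlorosilane under imidazole, a base too weak to trigger translactonisation or C1–C10 fragmentation of the activated lactone.

Step 25
Reactants: 35 silicon-tethered diene/dienophile
Product: 36 cycloadduct (ring C cyclohexene C12=C13 cis-fused to the lactone at C8–C9; oxasilinane C1–O–SiMe2–C11–C9–C10 cis-fused to ring C; silicon anti to the C15 acyl arm)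
Conditions: toluene (0.01 M), BHT, 110 °C, sealed tube
Reagents that add atoms: none
Why: A concerted, asynchronous normal-demand [4+2] cycloaddition of the tethered (Z)-dienylsilane onto C8=C9, whose LUMO is lowered by both the C7 lactone and the C15 ketone carbonyl; the closest known reaction type is the temporary-silicon-tethered (dienylsilyl ether) intramolecular Diels–Alder reaction. Ring C (C8–C9–C11–C12–C13–C14) closes by the cycloaddition itself through the C9–C11 and C8–C14 bonds, and the six-membered ring C1–O–Si–C11–C9–C10 closes at the same time as the tether ring of a type 1 intramolecular cycloaddition with a four-atom link, chair-like, with C9–C11 axial on the lactone half-chair and gauche to the equatorial C1–O bond. C9 is controlled by the O–Si link, which can bring C11 only to the C9 face syn to C1 (the other face is in addition screened by the C5 CH2SiMe2Ph arm), and C8 follows from suprafacial addition to the ring (Z)-alkene, which gives the cis ring C/lactone fusion with C15 cis to H-9. C11 is controlled by the diene geometry: a silyl group in the inside (Z) position can only be linked to an exo C10, so the oxasilinane is cis-fused, the C15 acyl group is endo and silicon ends up on the ring C face opposite to C15. The step needs π-facial selectivity at C9, the C9–C11/C8–C14 pairing against the weak intrinsic regiochemical bias of a 1-silyldiene, and enough reactivity to offset the neopentyl C9 and the strained s-cis form of a Z-diene; the first two are imposed by the short tether, the third by double activation and intramolecularity.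

Step 26
Reactants: 36 cycloadduct
Product: 38 bicyclo[3.2.1]octene keto lactone (C11=C12; C16 OMe/CH3 either epimer; free C1 hydroxyl; 19-OBn; 6-SiMe2Ph), via O-1 silyl triflate 37 (not isolated)
Conditions: TMSOTf (1.2 equiv), 2,6-di-tert-butyl-4-methylpyridine, CH2Cl2, −78 → −20 °C; aq NaHCO3; then 1 M HCl/THF, 0 °C
Reagents that add atoms: none
Why: Intramolecular Hosomi–Sakurai reaction: TMSOTf ionises the C16 ketal to the oxocarbenium ion, which C13 of the allylsilane attacks anti to silicon (anti SE2′, from the boat form of ring C in which C11–Si is pseudoaxial and the endo C15 arm lies under C13), a 5-exo closure that can bridge only on the C15 face and thus sets C13, moves the alkene to C11=C12 and expels the tether silicon, which the acidic work-up washes off O-1.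

Step 27
Reactants: 38 bicyclooctene keto lactone
Product: 39 saturated 1,19-diol (C11–C12 single bond; C16 OMe; 6-SiMe2Ph)
Conditions: H2 (1 atm), 10% Pd/C, EtOAc/EtOH, rt
Reagents that add atoms: none
Why: Heterogeneous hydrogenation saturates the disubstituted C11=C12 alkene and hydrogenolyses the benzyl ether in the same operation, while arylsilane, ketone and lactone are inert.

Step 28
Reactants: 39 1,19-diol
Product: 40 1,19-diacetate
Conditions: Ac2O, pyridine, DMAP (cat.), CH2Cl2, rt
Reagents that add atoms: acetic anhydride, CC(=O)OC(C)=O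
Why: DMAP-catalysed acetylation caps the two free hydroxyls with their final groups and is done at once so that O-1 cannot translactonise onto C7.

Step 29
Reactants: 40 16-methoxy ketone diacetate
Product: 41 16-methyl 15-ketone (C16 epimers; 1,19-diacetate; 6-SiMe2Ph)
Conditions: SmI2 (3 equiv), DMPU, MeOH, THF, −78 → 0 °C
Reagents that add atoms: none
Why: SmI2 reduction of an α-alkoxy ketone (ketyl formation, loss of methoxide, second electron transfer, protonation of the samarium enolate) removes the C16 oxygen, and the C16 configuration does not matter because the centre becomes sp2 later.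

Step 30
Reactants: 41 C6 silane
Product: 42 C6 primary alcohol (1,19-diacetate; 16-methyl 15-ketone)
Conditions: Hg(OAc)2 (1.3 equiv), AcOOH (32% in AcOH), rt
Reagents that add atoms: peracetic acid, CC(=O)OO
Why: Fleming–Tamao oxidation (mercuridesilylation of the phenyl group, then peracid-induced 1,2-shift of C6 from silicon to oxygen) in an acidic medium that spares the acetates and the non-enolisable β-keto lactone, which basic peroxide could cleave, and it is placed before the enone exists so that no epoxidation can compete.

Step 31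
Reactants: 42 keto alcohol
Product: 43 C15 trimethylsilyl enol ether (C15=C16) with C6 O-TMS ether
Conditions: TMSOTf (4 equiv), Et3N (8 equiv), CH2Cl2, 0 °C → rt
Reagents that add atoms: trimethylsilyl triflate, C[Si](C)(C)OS(=O)(=O)C(F)(F)F
Why: Soft enolisation: C16 is the only enolisable position of the C15 ketone because C8 is quaternary, the amine base is too weak to enolise the acetates appreciably, and the C6 hydroxyl is masked in passing.

Step 32
Reactants: 43 bis-silyl compound
Product: 45 target CNP0105570.2, via C6 TMS ether 44 (not isolated)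
Conditions: Pd(OAc)2 (1.1 equiv), MeCN, rt → 40 °C; then 1 M HCl/THF, 0 °C
Reagents that add atoms: none
Why: Saegusa–Ito oxidation: the palladium enolate at C16 can undergo β-hydride elimination only toward the C17 methyl group because elimination toward the C13 bridgehead would give an anti-Bredt alkene, so the exo-methylene ketone results, and brief acid removes the primary TMS ether.

Compound list
1 | benzoic acid | OC(=O)c1ccccc1 | starting material
2 | dilithium dienediolate from Birch reduction of benzoate | [Li+].[Li+].[O-]C([O-])=C1C=CCC=C1 | intermediate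
3 | 1-methylcyclohexa-2,5-diene-1-carboxylic acid | CC1(C(=O)O)C=CCC=C1 | intermediate
4 | (1-methylcyclohexa-2,5-dien-1-yl)methanol | CC1(CO)C=CCC=C1 | intermediate
5 | tert-butyldimethyl[(1-methylcyclohexa-2,5-dien-1-yl)methoxy]silane | CC1(CO[Si](C)(C)C(C)(C)C)C=CCC=C1 | intermediate
6 | 4-{[(tert-butyldimethylsilyl)oxy]methyl}-4-methylcyclohexa-2,5-dien-1-one | CC1(CO[Si](C)(C)C(C)(C)C)C=CC(=O)C=C1 | intermediate
7 | diethoxy(methyl)silyl dienol ether of 8 | CCO[Si](C)(OCC)OC1=CC[C@@](C)(CO[Si](C)(C)C(C)(C)C)C=C1 | intermediate
8 | (R)-4-{[(tert-butyldimethylsilyl)oxy]methyl}-4-methylcyclohex-2-en-1-one | O=C1CC[C@@](C)(CO[Si](C)(C)C(C)(C)C)C=C1 | intermediate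
9 | (R)-2-iodo derivative of 8 | O=C1CC[C@@](C)(CO[Si](C)(C)C(C)(C)C)C=C1I | intermediate
10 | methyl (R)-3-{[(tert-butyldimethylsilyl)oxy]methyl}-3-methyl-6-oxocyclohex-1-ene-1-carboxylate | O=C1CC[C@@](C)(CO[Si](C)(C)C(C)(C)C)C=C1C(=O)OC | intermediate
11 | methyl (R)-3-(hydroxymethyl)-3-methyl-6-oxocyclohex-1-ene-1-carboxylate | O=C1CC[C@@](C)(CO)C=C1C(=O)OC | intermediate
12 | (bromomethyl)chlorodimethylsilane | BrC[Si](C)(C)Cl | starting material
13 | methyl (R)-3-({[(bromomethyl)dimethylsilyl]oxy}methyl)-3-methyl-6-oxocyclohex-1-ene-1-carboxylate | O=C1CC[C@@](C)(CO[Si](C)(C)CBr)C=C1C(=O)OC | intermediate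
14 | cis-fused oxasilinane β-keto ester (C19–O–SiMe2–C6 ring, C10 epimers/enol) | COC(=O)C1C(=O)CC[C@@](C)(CO[Si](C)(C)C2)[C@H]12 | intermediate
15 | β-keto ester with C19 CH2OH and C6 CH2SiMe2Ph | COC(=O)C1C(=O)CC[C@@](C)(CO)[C@H]1C[Si](C)(C)c1ccccc1 | intermediate
16 | C19 benzyl ether of 15 | COC(=O)C1C(=O)CC[C@@](C)(COCc2ccccc2)[C@H]1C[Si](C)(C)c1ccccc1 | intermediate
17 | C10-quaternary keto ester with C9 CH2OH | OC[C@]1(C(=O)OC)C(=O)CC[C@@](C)(COCc2ccccc2)[C@H]1C[Si](C)(C)c1ccccc1 | intermediate
18 | 1,9-diol ester | OC[C@]1(C(=O)OC)[C@@H](O)CC[C@@](C)(COCc2ccccc2)[C@H]1C[Si](C)(C)c1ccccc1 | intermediate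
19 | 1,9-acetonide ester | CC1(C)OC[C@]2(C(=O)OC)[C@@H](O1)CC[C@@](C)(COCc3ccccc3)[C@H]2C[Si](C)(C)c1ccccc1 | intermediate
20 | C20 alcohol, 1,9-acetonide | CC1(C)OC[C@]2(CO)[C@@H](O1)CC[C@@](C)(COCc3ccccc3)[C@H]2C[Si](C)(C)c1ccccc1 | intermediate
21 | methyl acetate | COC(C)=O | starting material
22 | methyl 2,2-dimethoxypropanoate | COC(=O)C(C)(OC)OC | starting material
23 | lithium enolate of methyl acetate | [Li+].C=C([O-])OC | intermediate
24 | methyl 4,4-dimethoxy-3-oxopentanoate | COC(=O)CC(=O)C(C)(OC)OC | intermediate
25 | C20 4,4-dimethoxy-3-oxopentanoate, 1,9-acetonide | CC1(C)OC[C@]2(COC(=O)CC(=O)C(C)(OC)OC)[C@@H](O1)CC[C@@](C)(COCc3ccccc3)[C@H]2C[Si](C)(C)c1ccccc1 | intermediate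
26 | 1,9-diol C20 β-keto ester | OC[C@]1(COC(=O)CC(=O)C(C)(OC)OC)[C@@H](O)CC[C@@](C)(COCc2ccccc2)[C@H]1C[Si](C)(C)c1ccccc1 | intermediate
27 | C9 aldehyde | O=C[C@]1(COC(=O)CC(=O)C(C)(OC)OC)[C@@H](O)CC[C@@](C)(COCc2ccccc2)[C@H]1C[Si](C)(C)c1ccccc1 | intermediate
28 | ring-A-spiro 3-acyl-5,6-dihydropyran-2-one, free C1 hydroxyl | CC(OC)(OC)C(=O)C3=C[C@]1(COC3=O)[C@@H](O)CC[C@@](C)(COCc2ccccc2)[C@H]1C[Si](C)(C)c1ccccc1 | intermediate
29 | but-1-en-3-yne | C=CC#C | starting material
30 | lithium but-3-en-1-yn-1-ide | [Li+].[C-]#CC=C | intermediate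
31 | (but-3-en-1-yn-1-yl)dimethylsilane | C=CC#C[SiH](C)C | intermediate
32 | diisobutyl[(Z)-1-(dimethylsilyl)buta-1,3-dien-1-yl]alane (Si cis to vinyl) | C=C/C=C(\[SiH](C)C)[Al](CC(C)C)CC(C)C | intermediate
33 | [(Z)-buta-1,3-dien-1-yl]dimethylsilane | C=C/C=C\[SiH](C)C | intermediate
34 | chloro(dimethyl)[(Z)-buta-1,3-dien-1-yl]silane | C=C/C=C\[Si](C)(C)Cl | intermediate
35 | C1 O-[(Z)-dienyl]dimethylsilyl ether of 28 | CC(OC)(OC)C(=O)C3=C[C@]1(COC3=O)[C@@H](O[Si](C)(C)/C=C\C=C)CC[C@@](C)(COCc2ccccc2)[C@H]1C[Si](C)(C)c1ccccc1 | intermediate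
36 | Diels–Alder adduct with C11 allylsilane in the C1–O–Si ring | CC(OC)(OC)C(=O)[C@]23CC=C[C@@H]([Si]4(C)C)[C@H]2[C@]1(COC3=O)[C@@H](O4)CC[C@@](C)(COCc5ccccc5)[C@H]1C[Si](C)(C)c1ccccc1 | intermediate
37 | ring-D-closed O-1 dimethylsilyl triflate | COC1(C)C(=O)[C@]23C[C@H]1C=C[C@H]2[C@]1(COC3=O)[C@@H](O[Si](C)(C)OS(=O)(=O)C(F)(F)F)CC[C@@](C)(COCc4ccccc4)[C@H]1C[Si](C)(C)c1ccccc1 | intermediate
38 | bicyclo[3.2.1]octene keto lactone, C16 OMe, free C1 hydroxyl | COC1(C)C(=O)[C@]23C[C@H]1C=C[C@H]2[C@]1(COC3=O)[C@@H](O)CC[C@@](C)(COCc4ccccc4)[C@H]1C[Si](C)(C)c1ccccc1 | intermediate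
39 | saturated 1,19-diol | COC1(C)C(=O)[C@]23C[C@H]1CC[C@H]2[C@]1(COC3=O)[C@@H](O)CC[C@@](C)(CO)[C@H]1C[Si](C)(C)c1ccccc1 | intermediate
40 | 1,19-diacetate | COC1(C)C(=O)[C@]23C[C@H]1CC[C@H]2[C@]1(COC3=O)[C@@H](OC(C)=O)CC[C@@](C)(COC(C)=O)[C@H]1C[Si](C)(C)c1ccccc1 | intermediate
41 | 16-methyl 15-ketone, 6-SiMe2Ph | CC1C(=O)[C@]23C[C@H]1CC[C@H]2[C@]1(COC3=O)[C@@H](OC(C)=O)CC[C@@](C)(COC(C)=O)[C@H]1C[Si](C)(C)c1ccccc1 | intermediate
42 | C6 alcohol, 16-methyl 15-ketone | CC1C(=O)[C@]23C[C@H]1CC[C@H]2[C@]1(COC3=O)[C@@H](OC(C)=O)CC[C@@](C)(COC(C)=O)[C@H]1CO | intermediate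
43 | C15 TMS enol ether, C6 O-TMS | CC1=C(O[Si](C)(C)C)[C@]23C[C@H]1CC[C@H]2[C@]1(COC3=O)[C@@H](OC(C)=O)CC[C@@](C)(COC(C)=O)[C@H]1CO[Si](C)(C)C | intermediate
44 | C6 O-TMS ether of the target | C=C1C(=O)[C@]23C[C@H]1CC[C@H]2[C@]1(COC3=O)[C@@H](OC(C)=O)CC[C@@](C)(COC(C)=O)[C@H]1CO[Si](C)(C)C | intermediate
45 | CNP0105570.2 | C=C1C(=O)[C@]23C[C@H]1CC[C@H]2[C@]1(COC3=O)[C@@H](OC(C)=O)CC[C@@](C)(COC(C)=O)[C@H]1CO | target

Total step count: 32. Longest linear sequence: 28 steps (steps 1–16, 18–20 and 24–32). Steps 17 and 21–23 are side branches.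

Steps most likely to fail

Step 25. The cycloaddition may be too slow. The Z-dienylsilane reaches its s-cis form only with strain and C9 is neopentyl, so loss of the silyl ether or polymerisation of the diene could win. The fallback gives up the tether and sets out from 28. Compound 28 is heated with an excess of buta-1,3-diene (toluene, BHT, sealed tube) in an intermolecular Diels–Alder reaction. The C5 CH2SiMe2Ph arm blocks the C9 face syn to C5, and this should give the silicon-free cyclohexene lactone F1. Ring D is then closed by a Prins-type cyclisation (TMSOTf, hindered pyridine base, CH2Cl2). The C16 oxocarbenium ion is attacked by C13 of the C12=C13 alkene, and the C12 cation can lose only H-11 because C13 is a bridgehead. The route is rejoined at 38.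

Step 26. Ionisation of the ketone-deactivated ketal may be slower than protodesilylation, or the C11–Si bond held in the oxasilinane may overlap poorly with the alkene. The fallback sets out from 36 and replaces the oxocarbenium electrophile by a chelated carbonyl group. The ketal is hydrolysed under near-neutral conditions (LiBF4, wet MeCN) to the 1,2-diketone cycloadduct F2. TiCl4 (CH2Cl2, −78 °C), chelated by the two adjacent carbonyl groups, then promotes allylsilane addition to the C16 ketone. After work-up this gives the C16 tertiary carbinol F3. Hydrogenation as in step 27 gives the saturated triol F4. Acetylation as in step 28 leaves the tertiary hydroxyl free and gives the 1,19-diacetate ketol F5. SmI2 reduction of this α-hydroxy ketone rejoins the route at 41.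

Step 11. Phenyllithium may be consumed by further deprotonation of the enolate, or may attack the carbonyl groups faster than it opens the six-membered Si–O ring. The fallback sets out from 14 and separates ring opening from aryl transfer. HF·pyridine (THF, no basic work-up) opens the ring to the hydroxy fluorosilane F6. The acid-catalysed trichloroacetimidate benzylation of step 12 gives the benzyl ether fluorosilane F7. PhMgBr (2.5 equiv, THF, 0 °C → rt) first forms the inert chelated magnesium enolate and then substitutes fluoride at silicon. The route is rejoined at 16.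

Further compounds
F1 | step 25 | butadiene cycloadduct of 28 (C12=C13, no silicon on C11, free C1 hydroxyl) | CC(OC)(OC)C(=O)[C@]23CC=CC[C@H]2[C@]1(COC3=O)[C@@H](O)CC[C@@](C)(COCc4ccccc4)[C@H]1C[Si](C)(C)c1ccccc1
F2 | step 26 | 1,2-diketone (C15, C16) cycloadduct with intact C1–O–Si–C11 ring | CC(=O)C(=O)[C@]23CC=C[C@@H]([Si]4(C)C)[C@H]2[C@]1(COC3=O)[C@@H](O4)CC[C@@](C)(COCc5ccccc5)[C@H]1C[Si](C)(C)c1ccccc1
F3 | step 26 | bicyclo[3.2.1]octene keto lactone with C16 tertiary hydroxyl and free C1 hydroxyl | CC1(O)C(=O)[C@]23C[C@H]1C=C[C@H]2[C@]1(COC3=O)[C@@H](O)CC[C@@](C)(COCc4ccccc4)[C@H]1C[Si](C)(C)c1ccccc1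
F4 | step 26 | saturated 1,16,19-triol | CC1(O)C(=O)[C@]23C[C@H]1CC[C@H]2[C@]1(COC3=O)[C@@H](O)CC[C@@](C)(CO)[C@H]1C[Si](C)(C)c1ccccc1
F5 | step 26 | 1,19-diacetate with free C16 hydroxyl | CC1(O)C(=O)[C@]23C[C@H]1CC[C@H]2[C@]1(COC3=O)[C@@H](OC(C)=O)CC[C@@](C)(COC(C)=O)[C@H]1C[Si](C)(C)c1ccccc1
F6 | step 11 | β-keto ester with C19 CH2OH and C6 CH2SiMe2F | COC(=O)C1C(=O)CC[C@@](C)(CO)[C@H]1C[Si](C)(C)F
F7 | step 11 | C19 benzyl ether of F6 | COC(=O)C1C(=O)CC[C@@](C)(COCc2ccccc2)[C@H]1C[Si](C)(C)F
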